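## Retrosynthetic overview

1. Numbering: pyran ring O1, C2 (=CH2), C3 (OH), C4, C5 (Br), C6 (Me2); carbocycle C1′ (bonded to C3), C2′, C3′, C4′ (Cl, Me), C5′ (Br), C6′. The feature used: inside the pyran ring, O1–C6(Me2)–C5–C4 is the skeleton of 3-hydroxy-3-methylbutan-2-one and C2–C3 is the carboxyl/keto pair of an α-keto acid. The heterocycle therefore reduces to one ester bond (O1–C2) and one aldol bond (C3–C4).
2. Endgame: C2=CH2 comes from the lactone C2=O by titanium methylenation, C5–Br from C5–OH by SN2 inversion, and C5–OH from the C5 ketone by hydride delivery directed by the C3–OH.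
3. Key disconnection: the pyran ring, in its 2,5-dioxo form, comes from the open α-keto ester by a catalytic asymmetric intramolecular aldol that forms C3–C4 and sets C3.
4. The α-keto ester comes from a 2-substituted acrylate by ozonolysis. The acrylate masks C3=O against electrophiles while the ring alkene is converted, by reagent-controlled epoxidation, HBr opening and a chloride-terminated 1,2-bromine shift, into the diequatorial C5′-Br/C4′-Cl pair.
5. The acrylate comes from (S)-limonene (isopropenyl CH3 oxidised to CO2H) and 3-hydroxy-3-methylbutan-2-one. Ring order: the carbocycle and C1′ are bought, and the pyran ring is the only ring built.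

Key step: step 9

Assumption: no close precedent fixes the sense of induction of the cinchona primary amine in step 9. Whether the quinidine- or the quinine-derived pseudo-enantiomer favours the Si face of C3 is to be established on the first run.

## Route

Step 1
Reactants: 1 (S)-(−)-limonene
Product: 4 2-[(1S)-4-methylcyclohex-3-en-1-yl]prop-2-en-1-ol, via allyllithium 2 (not isolated), via allylboronate 3 (not isolated)
Conditions: n-BuLi, TMEDA, hexane, rt, 16 h (1 in excess); B(OMe)3, Et2O, −78 °C → rt; 30% H2O2, aq NaOH, 0 °C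
Reagents that add atoms: n-butyllithium CCCC[Li] (Li of 2); trimethyl borate COB(OC)OC (B(OMe)2 of 3); hydrogen peroxide OO (O of 4)
Why: Allylic lithiation of limonene with n-BuLi·TMEDA is known to occur at the isopropenyl methyl group, away from the C1′ stereocentre, and borylation followed by peroxide oxidation gives a single alcohol because both termini of the 2-substituted allyl anion are equivalent CH2 groups.

Step 2
Reactants: 4 2-[(1S)-4-methylcyclohex-3-en-1-yl]prop-2-en-1-ol
Product: 5 2-[(1S)-4-methylcyclohex-3-en-1-yl]prop-2-enal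
Conditions: activated MnO2 (excess), CH2Cl2, rt
Reagents that add atoms: none
Why: MnO2 oxidation is selective for the allylic alcohol and is neutral, so neither the ring alkene nor the allylic C1′–H is touched.

Step 3
Reactants: 5 2-[(1S)-4-methylcyclohex-3-en-1-yl]prop-2-enal
Product: 6 2-[(1S)-4-methylcyclohex-3-en-1-yl]prop-2-enoic acid
Conditions: NaClO2, NaH2PO4, 2-methyl-2-butene (large excess), t-BuOH/H2O, 0 °C → rt
Reagents that add atoms: sodium chlorite [Na+].[O-]Cl=O
Why: Pinnick oxidation takes the enal to the acid at about pH 4 without attacking C=C bonds, provided the excess 2-methyl-2-butene removes the hypochlorous acid before it reaches the trisubstituted ring alkene.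

Step 4
Reactants: 6 2-[(1S)-4-methylcyclohex-3-en-1-yl]prop-2-enoic acid; 7 3-hydroxy-3-methylbutan-2-one
Product: 9 2-methyl-3-oxobutan-2-yl 2-[(1S)-4-methylcyclohex-3-en-1-yl]prop-2-enoate, via mixed anhydride 8 (not isolated)
Conditions: 2,4,6-Cl3C6H2COCl, Et3N, toluene, rt; then 7, DMAP, toluene, rt → 50 °C
Reagents that add atoms: 2,4,6-trichlorobenzoyl chloride O=C(Cl)c1c(Cl)cc(Cl)cc1Cl (aroyl group of 8 only)
Why: Yamaguchi esterification delivers the acyl group through the DMAP acylpyridinium ion, which is reactive enough for the tertiary α-ketol and liberates no HCl that could add to the ring alkene, and the acid has no α-hydrogen, so no ketene forms and C1′ is not at risk.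

Step 5
Reactants: 9 2-methyl-3-oxobutan-2-yl 2-[(1S)-4-methylcyclohex-3-en-1-yl]prop-2-enoate
Product: 10 2-methyl-3-oxobutan-2-yl 2-[(1R,3S,6S)-6-methyl-7-oxabicyclo[4.1.0]heptan-3-yl]prop-2-enoate (epoxide oxygen trans to the side chain, methyl cis to it)
Conditions: D-fructose-derived Shi ketone (30 mol %), Oxone, K2CO3, Bu4NHSO4 (cat.), MeCN–CH2(OMe)2 / aq Na2B4O7–Na2EDTA buffer (pH ≈ 10.5), 0 °C, short reaction time
Reagents that add atoms: potassium peroxymonosulfate (Oxone) [K+].[O-]S(=O)(=O)OO
Why: Shi epoxidation: the chiral dioxirane oxidises only the electron-rich trisubstituted ring alkene (the acrylate is too electron-poor), and since the remote C1′ centre gives the two faces no intrinsic bias the D-fructose-derived ketone decides through its spiro transition state, which for 1-substituted cyclohexenes delivers oxygen to the face that here lies trans to the side chain (C4′ S, C5′ R at this stage).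

Step 6
Reactants: 10 the epoxy acrylate
Product: 11 2-methyl-3-oxobutan-2-yl 2-[(1S,3R,4R)-4-bromo-3-hydroxy-4-methylcyclohexyl]prop-2-enoate (Br and OH trans-diaxial, Br cis to the side chain)
Conditions: 48% aq HBr (1.05 equiv), Et2O, −20 °C; rapid chromatography on neutral silica
Reagents that add atoms: hydrogen bromide Br
Why: Acid-promoted epoxide opening in which the Markovnikov preference and the Fürst–Plattner rule point to the same carbon, so bromide enters at tertiary C4′ with inversion and gives the trans-diaxial bromohydrin, as in the textbook opening of 1-methylcyclohexene oxide by HBr, while material from any trans-epoxide becomes a constitutional isomer (secondary bromide, tertiary alcohol) that chromatography removes.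

Step 7
Reactants: 11 the tertiary-bromide bromohydrin
Product: 14 2-methyl-3-oxobutan-2-yl 2-[(1S,3S,4S)-3-bromo-4-chloro-4-methylcyclohexyl]prop-2-enoate, via chlorosulfite 12 (not isolated), via bromonium chloride 13 (not isolated)
Conditions: SOCl2, 2,6-lutidine, CH2Cl2, −40 °C → rt
Reagents that add atoms: thionyl chloride O=S(Cl)Cl
Why: Neighbouring-group participation by bromine: the axial C4′–Br bond lies antiperiplanar to the axial chlorosulfite and expels it to give bromonium ion 13 on the face cis to the side chain, chloride then opens 13 from the other face at C4′, the tertiary carbon that carries most of the charge (the regiochemistry of BrCl addition to trisubstituted alkenes), so that Br ends equatorial on C5′ (S) and Cl equatorial on C4′ (S), and the electron-poor acrylate cannot take up Br+ and scramble the ion.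

Step 8
Reactants: 14 the bromochloro acrylate
Product: 16 2-methyl-3-oxobutan-2-yl 2-[(1S,3S,4S)-3-bromo-4-chloro-4-methylcyclohexyl]-2-oxoacetate, via ozonide 15 (not isolated)
Conditions: O3, CH2Cl2, −78 °C; Me2S, −78 °C → rt; dried azeotropically
Reagents that add atoms: ozone [O-][O+]=O
Why: Ozonolysis of a 2-substituted acrylate is the standard route to an α-keto ester, the methylene is the only C=C left, and the base-free conditions at −78 °C leave the now enolisable C1′ centre intact.

Step 9
Reactants: 16 the α-keto ester of 3-hydroxy-3-methylbutan-2-one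
Product: 18 (3R)-3-[(1S,3S,4S)-3-bromo-4-chloro-4-methylcyclohexyl]-3-hydroxy-6,6-dimethyloxane-2,5-dione, via catalyst enamine 17 (not isolated)
Conditions: 9-amino-9-deoxy-epi-quinidine or 9-amino-9-deoxy-epi-quinine (20 mol %, whichever gives 3R), AcOH (60 mol %), toluene (0.05 M), 0 °C → rt
Reagents that add atoms: 9-amino-9-deoxy-epi-quinidine or 9-amino-9-deoxy-epi-quinine NC(c1ccnc2ccc(OC)cc12)C1CC2CCN1CC2C=C (catalyst; its atoms are in 17 only and leave again)
Why: Proposed new method: the primary amine of the catalyst condenses with the C5 methyl ketone, which can tautomerise only toward C4 because C6 is quaternary, enamine 17 adds through C4 to the C3 keto group, the most electrophilic carbonyl present, and hydrolysis of the iminium ion releases 18 and the catalyst. The closest known reactions are the primary-amine-catalysed aldol addition of methyl ketones to α-keto esters and the cinchona-amine-catalysed 6-enolendo aldolisation of diketones; what is new is that the tether is an ester and the ring formed a δ-lactone. The single ring closes in the 6-(enolendo)-exo-trig mode, for which the ester must leave its preferred Z rotamer for the E rotamer of a δ-lactone, a cost that the C6 gem-dimethyl group and the high electrophilicity of C3 should offset. C3 is set by the catalyst, whose protonated quinuclidine should hydrogen-bond to the C3 carbonyl oxygen and expose the Si face to C4 (giving 3R), while the neighbouring C1′ centre is expected to have little say. The step needs chemoselectivity (C4 onto C3 and not onto the ester carbon C2, no enolisation of C3 toward C1′, no dehydration of the aldol), which rests on the acetic-acid-buffered, weakly basic medium, on the low temperature and on the tert-alkyl ester being too hindered for easy aminolysis. Any C3 epimer is a diastereomer and is removed by chromatography.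

Step 10
Reactants: 18 the hydroxy lactone ketone
Product: 19 (3R,5S)-3-[(1S,3S,4S)-3-bromo-4-chloro-4-methylcyclohexyl]-3,5-dihydroxy-6,6-dimethyloxan-2-one (3,5-trans diol)
Conditions: Me4NBH(OAc)3, MeCN/AcOH, −30 °C; neutral work-up, used at once
Reagents that add atoms: none
Why: Evans–Saksena reduction: the reagent does not reduce ketones on its own but exchanges an acetate for the C3 hydroxyl, which is axial when the cyclohexyl group is equatorial, and hands its hydride to C5 on that same face, which sets C5 as S (3,5-trans diol) and leaves lactone and halides alone.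

Step 11
Reactants: 19 the 3,5-trans diol lactone
Product: 21 (3R,5R)-5-bromo-3-[(1S,3S,4S)-3-bromo-4-chloro-4-methylcyclohexyl]-3-hydroxy-6,6-dimethyloxan-2-one, via C5 triflate 20 (not isolated)
Conditions: Tf2O (1.05 equiv), 2,6-lutidine, CH2Cl2, −40 °C; then n-Bu4NBr (excess), toluene, 0 °C → rt
Reagents that add atoms: triflic anhydride O=S(=O)(OS(=O)(=O)C(F)(F)F)C(F)(F)F (triflyl group of 20 only); tetrabutylammonium bromide CCCC[N+](CCCC)(CCCC)CCCC.[Br-]
Why: Triflate displacement (SN2, inversion): only the secondary C5–OH is sulfonylated, bromide then enters from the face of the C3–OH and sets C5 as R, and the usual failures of 3-sulfonyloxy-2,2-dimethyltetrahydropyrans are damped here because O1 is an acyl oxygen that cannot bridge to C5 (no ring contraction) and the equatorial triflate has no antiperiplanar hydrogen for E2.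

Step 12
Reactants: 21 the bromo hydroxy lactone
Product: 22 (3R,5R)-5-bromo-3-[(1S,3S,4S)-3-bromo-4-chloro-4-methylcyclohexyl]-6,6-dimethyl-3-(trimethylsilyloxy)oxan-2-one
Conditions: TMSOTf, 2,6-lutidine, CH2Cl2, −78 → 0 °C
Reagents that add atoms: trimethylsilyl triflate C[Si](C)(C)OS(=O)(=O)C(F)(F)F
Why: Silylation with a silyl triflate and a hindered pyridine is the standard answer to crowded tertiary alcohols and removes the only acidic proton before the organotitanium step.

Step 13
Reactants: 22 the silylated lactone
Product: 23 [(3R,5R)-5-bromo-3-[(1S,3S,4S)-3-bromo-4-chloro-4-methylcyclohexyl]-6,6-dimethyl-2-methylideneoxan-3-yl]oxy-trimethylsilane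
Conditions: Cp2TiMe2 (3 equiv), toluene, 70 °C, dark; filtration through basic alumina
Reagents that add atoms: dimethyltitanocene C[Ti+2]C.c1cc[cH-]c1.c1cc[cH-]c1
Why: Petasis methylenation: thermolysis of Cp2TiMe2 gives Cp2Ti=CH2, which converts lactone carbonyls into exocyclic enol ethers by [2+2] addition and cycloreversion, is neither Lewis acidic nor basic enough to disturb the tertiary chloride and the two secondary bromides, and cannot lead to an endocyclic isomer because C3 bears no hydrogen.

Step 14
Reactants: 23 the silylated enol ether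
Product: 24 (3R,5R)-5-bromo-3-[(1S,3S,4S)-3-bromo-4-chloro-4-methylcyclohexyl]-6,6-dimethyl-2-methylideneoxan-3-ol (target, CNP0106480.1)
Conditions: TBAF, THF, 0 °C; pH 7 buffer work-up, Et3N-deactivated silica
Reagents that add atoms: none
Why: Fluoride-induced desilylation works under non-acidic conditions, which the acid-labile 2-methylidene pyran needs, and a trimethylsilyl ether should fall off at 0 °C before fluoride can act as a base on the halides.

## Compound list

1 | (S)-(−)-limonene | C=C(C)[C@H]1CCC(C)=CC1 | starting material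
2 | 2-[(1S)-4-methylcyclohex-3-en-1-yl]allyllithium | [Li]CC(=C)[C@H]1CCC(C)=CC1 | intermediate (not isolated)
3 | dimethyl 2-[(1S)-4-methylcyclohex-3-en-1-yl]allylboronate | COB(OC)CC(=C)[C@H]1CCC(C)=CC1 | intermediate (not isolated)
4 | 2-[(1S)-4-methylcyclohex-3-en-1-yl]prop-2-en-1-ol | C=C(CO)[C@H]1CCC(C)=CC1 | intermediate
5 | 2-[(1S)-4-methylcyclohex-3-en-1-yl]prop-2-enal | C=C(C=O)[C@H]1CCC(C)=CC1 | intermediate
6 | 2-[(1S)-4-methylcyclohex-3-en-1-yl]prop-2-enoic acid | C=C(C(=O)O)[C@H]1CCC(C)=CC1 | intermediate
7 | 3-hydroxy-3-methylbutan-2-one | CC(=O)C(C)(C)O | starting material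
8 | mixed anhydride of 6 and 2,4,6-trichlorobenzoic acid | C=C(C(=O)OC(=O)c1c(Cl)cc(Cl)cc1Cl)[C@H]1CCC(C)=CC1 | intermediate (not isolated)
9 | 2-methyl-3-oxobutan-2-yl 2-[(1S)-4-methylcyclohex-3-en-1-yl]prop-2-enoate | C=C(C(=O)OC(C)(C)C(C)=O)[C@H]1CCC(C)=CC1 | intermediate
10 | 2-methyl-3-oxobutan-2-yl 2-[(1R,3S,6S)-6-methyl-7-oxabicyclo[4.1.0]heptan-3-yl]prop-2-enoate | C=C(C(=O)OC(C)(C)C(C)=O)[C@H]1CC[C@]2(C)O[C@@H]2C1 | intermediate
11 | 2-methyl-3-oxobutan-2-yl 2-[(1S,3R,4R)-4-bromo-3-hydroxy-4-methylcyclohexyl]prop-2-enoate | C=C(C(=O)OC(C)(C)C(C)=O)[C@H]1CC[C@@](C)(Br)[C@H](O)C1 | intermediate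
12 | chlorosulfite of 11 | C=C(C(=O)OC(C)(C)C(C)=O)[C@H]1CC[C@@](C)(Br)[C@H](OS(=O)Cl)C1 | intermediate (not isolated)
13 | C4′,C5′-bromonium chloride, Br cis to the side chain | C=C(C(=O)OC(C)(C)C(C)=O)[C@H]1CC[C@@]2(C)[Br+][C@H]2C1.[Cl-] | intermediate (not isolated)
14 | 2-methyl-3-oxobutan-2-yl 2-[(1S,3S,4S)-3-bromo-4-chloro-4-methylcyclohexyl]prop-2-enoate | C=C(C(=O)OC(C)(C)C(C)=O)[C@H]1CC[C@](C)(Cl)[C@@H](Br)C1 | intermediate
15 | 1,2,4-trioxolane (ozonide) of 14, ozonide carbon unassigned | CC(=O)C(C)(C)OC(=O)C1(OCOO1)[C@H]1CC[C@](C)(Cl)[C@@H](Br)C1 | intermediate (not isolated)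
16 | 2-methyl-3-oxobutan-2-yl 2-[(1S,3S,4S)-3-bromo-4-chloro-4-methylcyclohexyl]-2-oxoacetate | CC(=O)C(C)(C)OC(=O)C(=O)[C@H]1CC[C@](C)(Cl)[C@@H](Br)C1 | intermediate
17 | enamine of the C5 ketone of 16 with 9-amino-9-deoxy-epi-quinidine or 9-amino-9-deoxy-epi-quinine (catalyst stereochemistry not shown here or in step 9) | C=C(NC(c1ccnc2ccc(OC)cc12)C1CC2CCN1CC2C=C)C(C)(C)OC(=O)C(=O)[C@H]1CC[C@](C)(Cl)[C@@H](Br)C1 | intermediate (not isolated)
18 | (3R)-3-[(1S,3S,4S)-3-bromo-4-chloro-4-methylcyclohexyl]-3-hydroxy-6,6-dimethyloxane-2,5-dione | O=C1OC(C)(C)C(=O)C[C@@]1(O)[C@H]1CC[C@](C)(Cl)[C@@H](Br)C1 | intermediate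
19 | (3R,5S)-3-[(1S,3S,4S)-3-bromo-4-chloro-4-methylcyclohexyl]-3,5-dihydroxy-6,6-dimethyloxan-2-one | O=C1OC(C)(C)[C@@H](O)C[C@@]1(O)[C@H]1CC[C@](C)(Cl)[C@@H](Br)C1 | intermediate
20 | C5 triflate of 19 | O=C1OC(C)(C)[C@@H](OS(=O)(=O)C(F)(F)F)C[C@@]1(O)[C@H]1CC[C@](C)(Cl)[C@@H](Br)C1 | intermediate (not isolated)
21 | (3R,5R)-5-bromo-3-[(1S,3S,4S)-3-bromo-4-chloro-4-methylcyclohexyl]-3-hydroxy-6,6-dimethyloxan-2-one | O=C1OC(C)(C)[C@H](Br)C[C@@]1(O)[C@H]1CC[C@](C)(Cl)[C@@H](Br)C1 | intermediate
22 | C3 trimethylsilyl ether of 21 | O=C1OC(C)(C)[C@H](Br)C[C@@]1(O[Si](C)(C)C)[C@H]1CC[C@](C)(Cl)[C@@H](Br)C1 | intermediate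
23 | C3 trimethylsilyl ether of the target | C=C1OC(C)(C)[C@H](Br)C[C@@]1(O[Si](C)(C)C)[C@H]1CC[C@](C)(Cl)[C@@H](Br)C1 | intermediate
24 | (3R,5R)-5-bromo-3-[(1S,3S,4S)-3-bromo-4-chloro-4-methylcyclohexyl]-6,6-dimethyl-2-methylideneoxan-3-ol | C=C1OC(C)(C)[C@H](Br)C[C@@]1(O)[C@H]1CC[C@](C)(Cl)[C@@H](Br)C1 | target

## Step count and risks

Total step count: 14. Longest linear sequence: 14 steps, from 1 to 24. Compound 7 enters at step 4.

**Step 9 (key step, new method).**
- What may go wrong:
  - The ester may stay in its extended Z rotamer, so that ring closure is slow.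
  - Meanwhile the amine may condense with the more electrophilic C3 ketone and epimerise C1′.
  - The acyl group may migrate from O1 to the catalyst nitrogen and consume the catalyst.
  - Facial selectivity at C3 may be poor, or the aldol may dehydrate.
- Fallback: C3–C4 is made intermolecularly by known chemistry and the ring is closed afterwards at O1–C2. It sets out from 16 and 7 and comes back at 18.
  - Ketone 7 is silylated twice (TMSOTf, Et3N, CH2Cl2, 0 °C) to 3-methyl-2,3-bis(trimethylsilyloxy)but-1-ene F1.
  - F1 is added to the C3 ketone of 16 in a Mukaiyama aldol addition under a chelating chiral Lewis acid (Cu(OTf)2/tert-butyl-bis(oxazoline), ligand antipode chosen for Si-face attack, CH2Cl2, −78 → −20 °C). This reaction type is established for enol silanes and α-keto esters, and it should give the doubly silylated open-chain adduct F2.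
  - Dilute HCl in THF frees the open-chain dihydroxy diketo ester F3, from which any C3 epimer is removed by chromatography.
  - Camphorsulfonic acid in warm toluene then closes the lactone. The C6 hydroxyl attacks C2, 7 leaves as the alcohol, and 18 results.

**Step 11.**
- What may go wrong:
  - Bromide may be kept from C5 by the neighbouring gem-dimethyl carbon.
  - The syn-axial C3 hydroxyl may attack C5 itself and close an oxetane.
  - Triflic acid may be lost toward C4.
  - Before sulfonylation the acyl group may migrate from O1 to the C5 oxygen and contract the δ-lactone to a γ-lactone.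
- Fallback: double inversion in the open chain through an epoxide. It sets out from 18 and comes back at 21.
  - Corey–Bakshi–Shibata reduction of 18 with the (S)-oxazaborolidine and BH3·SMe2 (quaternary C6 as the large flank, C4H2 as the small one) should give the 3,5-cis diol lactone F4 (5R).
  - MsCl/Et3N gives the C5 mesylate F5.
  - K2CO3 in MeOH opens the lactone, and the freed C6 alkoxide at once displaces the mesylate (first inversion) to give the epoxy methyl ester F6. The C5 oxygen is never free, so it cannot form a γ-lactone.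
  - Li2NiBr4 in THF opens the epoxide at the secondary carbon C5 (second inversion) to give the bromohydrin methyl ester F7.
  - Camphorsulfonic acid in CH2Cl2 relactonises F7 through the C6 hydroxyl to 21.

**Step 7.**
- What may go wrong:
  - Chloride may capture the bromonium ion at the secondary carbon C5′, which is the Fürst–Plattner mode of opening.
  - HBr may be lost from the tertiary bromide before or after ionisation.
- Fallback: thermodynamic instead of kinetic control. It sets out from 11 and comes back at 14.
  - 11 is treated with SOCl2 in a non-polar solvent (pentane/Et2O), so that tight ion-pair return gives the diaxial 4-bromo-3-chloro isomer F8, or a mixture of F8 and 14.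
  - Without separation the material is heated in chlorobenzene or MeCN (80–100 °C).
  - This is the classical diaxial-to-diequatorial rearrangement of vicinal dihalides. The two halogens exchange carbons through the same bridged ion pair, which should lead to 14 with the stronger tertiary C–Cl bond and both halogens equatorial.

## Further compounds

F1 | step 9 | 3-methyl-2,3-bis(trimethylsilyloxy)but-1-ene | C=C(O[Si](C)(C)C)C(C)(C)O[Si](C)(C)C
F2 | step 9 | 2-methyl-3-oxobutan-2-yl (2R)-2-[(1S,3S,4S)-3-bromo-4-chloro-4-methylcyclohexyl]-5-methyl-4-oxo-2,5-bis(trimethylsilyloxy)hexanoate | CC(=O)C(C)(C)OC(=O)[C@@](O[Si](C)(C)C)(CC(=O)C(C)(C)O[Si](C)(C)C)[C@H]1CC[C@](C)(Cl)[C@@H](Br)C1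
F3 | step 9 | 2-methyl-3-oxobutan-2-yl (2R)-2-[(1S,3S,4S)-3-bromo-4-chloro-4-methylcyclohexyl]-2,5-dihydroxy-5-methyl-4-oxohexanoate | CC(=O)C(C)(C)OC(=O)[C@@](O)(CC(=O)C(C)(C)O)[C@H]1CC[C@](C)(Cl)[C@@H](Br)C1
F4 | step 11 | (3R,5R)-3-[(1S,3S,4S)-3-bromo-4-chloro-4-methylcyclohexyl]-3,5-dihydroxy-6,6-dimethyloxan-2-one | O=C1OC(C)(C)[C@H](O)C[C@@]1(O)[C@H]1CC[C@](C)(Cl)[C@@H](Br)C1
F5 | step 11 | C5 methanesulfonate of F4 | O=C1OC(C)(C)[C@H](OS(C)(=O)=O)C[C@@]1(O)[C@H]1CC[C@](C)(Cl)[C@@H](Br)C1
F6 | step 11 | methyl (2R)-2-[(1S,3S,4S)-3-bromo-4-chloro-4-methylcyclohexyl]-3-[(2S)-3,3-dimethyloxiran-2-yl]-2-hydroxypropanoate | COC(=O)[C@@](O)(C[C@@H]1OC1(C)C)[C@H]1CC[C@](C)(Cl)[C@@H](Br)C1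
F7 | step 11 | methyl (2R,4R)-4-bromo-2-[(1S,3S,4S)-3-bromo-4-chloro-4-methylcyclohexyl]-2,5-dihydroxy-5-methylhexanoate | COC(=O)[C@@](O)(C[C@@H](Br)C(C)(C)O)[C@H]1CC[C@](C)(Cl)[C@@H](Br)C1
F8 | step 7 | 2-methyl-3-oxobutan-2-yl 2-[(1S,3R,4R)-4-bromo-3-chloro-4-methylcyclohexyl]prop-2-enoate | C=C(C(=O)OC(C)(C)C(C)=O)[C@H]1CC[C@@](C)(Br)[C@H](Cl)C1
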